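**Retrosynthetic overview**
1. Target 16 is cut at the C8–C(=O) bond: an 8‑magnesiated 6‑prenylcoumarin phenoxide (from iodide 13) plus the enal‑lactol 8, joined by Grignard addition and in‑flask Oppenauer oxidation.
2. Lactol 8 comes from bicyclic lactone 7, which comes from an ester‑tethered intramolecular Diels–Alder reaction of triene ester 5 followed by conjugation; this forms the cyclohexene and γ‑lactone rings together and sets C5 and C6 from the carbinol centre.
3. Ester 5 comes from (2E)‑penta‑2,4‑dienoic acid 4 and (2S,3Z)‑pent‑3‑en‑2‑ol 3, made from (S)‑but‑3‑yn‑2‑ol 1, the only purchased stereocentre.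
4. Iodide 13 comes from coumarin 11 (Pechmann, pyranone ring) by C8 iodination and C6 prenylation.
5. Ring order: pyranone (arene branch); cyclohexene plus lactone (Diels–Alder); the lactone is opened again at the coupling.

Assumption: compounds 1, 4, 9 and 10 and all reagents are catalogue chemicals. Cyclohexene locants: C1 bears the acyl group, C5 the methyl, C6 the hydroxyethyl group, C1′ is the carbinol carbon. The target is (5R,6R,1′S), with the C5 methyl and C6 side chain cis.

**Step 1**
Reactants: 1 (2S)-but-3-yn-2-ol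
Product: 2 (2S)-pent-3-yn-2-ol
Conditions: n-BuLi (2.1 equiv), THF, −78 → −20 °C; MeI (1.05 equiv), DMPU, −20 °C → rt; H2O
Reagents that add atoms: iodomethane, CI
Why: Alkylation of the alkoxide/acetylide dianion occurs at the far more nucleophilic acetylide carbon (acetylide C‑alkylation), and the carbinol stereocentre is not involved.

**Step 2**
Reactants: 2 (2S)-pent-3-yn-2-ol
Product: 3 (2S,3Z)-pent-3-en-2-ol
Conditions: H2 (1 atm), Lindlar catalyst, quinoline, pentane, 0 °C
Reagents that add atoms: none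
Why: Lindlar semihydrogenation delivers H2 syn to give the Z‑alkene needed for the later cis C5/C6 relationship.

**Step 3**
Reactants: 3 (2S,3Z)-pent-3-en-2-ol; 4 (2E)-penta-2,4-dienoic acid
Product: 5 (2S,3Z)-pent-3-en-2-yl (2E)-penta-2,4-dienoate
Conditions: DCC, DMAP (cat.), BHT (cat.), CH2Cl2, 0 °C → rt
Reagents that add atoms: none
Why: Steglich esterification acylates the secondary allylic alcohol under neutral conditions with retention at the carbinol carbon and no allylic transposition.

**Step 4**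
Reactants: 5 (2S,3Z)-pent-3-en-2-yl (2E)-penta-2,4-dienoate
Product: 7 (3S,3aR,4R)-3,4-dimethyl-3a,4,5,6-tetrahydro-2-benzofuran-1(3H)-one, via Diels–Alder adduct 6 (not isolated)
Conditions: PhMe (0.01 M), BHT (cat.), sealed tube, 200 °C, 36 h; then DBU (0.5 equiv), 90 °C
Reagents that add atoms: none
Why: Intramolecular Diels–Alder reaction in which the Z‑alkene geometry fixes methyl and lactone carbon cis, and 1,3‑allylic strain at the (S)‑carbinol (H eclipsing the Z‑alkene, tether oxygen on the reacting face) sets both new centres R; DBU then moves the alkene into conjugation through the dienolate, erasing the ring‑fusion α‑centre so endo and exo adducts converge.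

**Step 5**
Reactants: 7 (3S,3aR,4R)-3,4-dimethyl-3a,4,5,6-tetrahydro-2-benzofuran-1(3H)-one
Product: 8 (3S,3aR,4R)-3,4-dimethyl-1,3,3a,4,5,6-hexahydro-2-benzofuran-1-ol
Conditions: DIBAL-H (1.1 equiv), CH2Cl2, −78 °C; aq. Rochelle salt
Reagents that add atoms: none
Why: Low‑temperature DIBAL‑H reduction stops at the lactol (1,2‑reduction of the unsaturated lactone), which is the ring tautomer of the γ‑hydroxy enal; no stereocentre of the carbon skeleton is affected.

**Step 6**
Reactants: 9 5-methoxybenzene-1,3-diol; 10 ethyl 2-methyl-3-oxobutanoate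
Product: 11 7-hydroxy-5-methoxy-3,4-dimethyl-2H-chromen-2-one
Conditions: conc. H2SO4, 0 °C → rt
Reagents that add atoms: none
Why: Pechmann condensation closes at the ring carbon flanked by OH and OMe (para to the second free OH), giving the 7‑hydroxy‑5‑methoxy isomer as the expected major product, purified by crystallisation.

**Step 7**
Reactants: 11 7-hydroxy-5-methoxy-3,4-dimethyl-2H-chromen-2-one
Product: 12 7-hydroxy-8-iodo-5-methoxy-3,4-dimethyl-2H-chromen-2-one
Conditions: NIS (1.0 equiv), TFA (cat.), MeCN, 0 °C → rt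
Reagents that add atoms: N-iodosuccinimide, O=C1CCC(=O)N1I
Why: Electrophilic aromatic iodination is expected mainly at C8 (ortho to OH, para to OMe), the usual site of attack in 5,7‑dioxygenated coumarins, with C3/C4 blocked by methyl groups; any 6‑iodo isomer is removed by chromatography.

**Step 8**
Reactants: 12 7-hydroxy-8-iodo-5-methoxy-3,4-dimethyl-2H-chromen-2-one
Product: 13 7-hydroxy-8-iodo-5-methoxy-3,4-dimethyl-6-(3-methylbut-2-en-1-yl)-2H-chromen-2-one
Conditions: NaH (1.1 equiv), PhMe, 0 °C; prenyl bromide (1.2 equiv), rt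
Reagents that add atoms: 1-bromo-3-methylbut-2-ene, CC(C)=CCBr
Why: Ortho C‑alkylation of a sodium phenoxide as a tight ion pair in a non‑polar solvent goes to C6, the only free ring position; the O‑prenyl ether by‑product is separated.

**Step 9**
Reactants: 13 7-hydroxy-8-iodo-5-methoxy-3,4-dimethyl-6-(3-methylbut-2-en-1-yl)-2H-chromen-2-one; 8 (3S,3aR,4R)-3,4-dimethyl-1,3,3a,4,5,6-hexahydro-2-benzofuran-1-ol
Product: 16 7-hydroxy-8-{(5R,6R)-6-[(1S)-1-hydroxyethyl]-5-methylcyclohex-1-ene-1-carbonyl}-5-methoxy-3,4-dimethyl-6-(3-methylbut-2-en-1-yl)-2H-chromen-2-one, via arylmagnesium reagent 14 (not isolated), via benzylic carbinol 15 (not isolated)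
Conditions: 13 (1.3 equiv), MeMgCl (1.3 equiv), LiCl, THF, −30 °C; i-PrMgCl·LiCl (1.35 equiv), −30 → −15 °C; add 8 pre‑treated with t-BuMgCl (1.0 equiv, THF, −40 °C), −40 → 0 °C; PhCHO (3 equiv), rt; aq. NH4Cl
Reagents that add atoms: none
Why: Iodine–magnesium exchange on the magnesium phenoxide (which also deactivates the coumarin carbonyl), 1,2‑Grignard addition to the enal form of the lactolate, and magnesium‑Oppenauer hydride transfer to benzaldehyde that oxidises only the benzylic/allylic alkoxide give the aryl enone directly; no stereocentre is touched and the labile carbinol is never isolated.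

**Compound list**
1 | (2S)-but-3-yn-2-ol | C#C[C@H](C)O | starting material
2 | (2S)-pent-3-yn-2-ol | CC#C[C@H](C)O | intermediate
3 | (2S,3Z)-pent-3-en-2-ol | C/C=C\[C@H](C)O | intermediate
4 | (2E)-penta-2,4-dienoic acid | C=C/C=C/C(=O)O | starting material
5 | (2S,3Z)-pent-3-en-2-yl (2E)-penta-2,4-dienoate | C=C/C=C/C(=O)O[C@@H](C)/C=C\C | intermediate
6 | (3S,3aR,4R)-3,4-dimethyl-3a,4,5,7a-tetrahydro-2-benzofuran-1(3H)-one, β,γ‑unsaturated Diels–Alder adduct, C7a epimers | O=C1C2C=CC[C@@H](C)[C@H]2[C@H](C)O1 | intermediate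
7 | (3S,3aR,4R)-3,4-dimethyl-3a,4,5,6-tetrahydro-2-benzofuran-1(3H)-one | O=C1C2=CCC[C@@H](C)[C@H]2[C@H](C)O1 | intermediate
8 | (3S,3aR,4R)-3,4-dimethyl-1,3,3a,4,5,6-hexahydro-2-benzofuran-1-ol, anomers, ring tautomer of (5R,6R)-6-[(1S)-1-hydroxyethyl]-5-methylcyclohex-1-ene-1-carbaldehyde | OC1C2=CCC[C@@H](C)[C@H]2[C@H](C)O1 | intermediate
9 | 5-methoxybenzene-1,3-diol | COc1cc(O)cc(O)c1 | starting material
10 | ethyl 2-methyl-3-oxobutanoate | CCOC(=O)C(C)C(C)=O | starting material
11 | 7-hydroxy-5-methoxy-3,4-dimethyl-2H-chromen-2-one | COc1cc(O)cc2oc(=O)c(C)c(C)c12 | intermediate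
12 | 7-hydroxy-8-iodo-5-methoxy-3,4-dimethyl-2H-chromen-2-one | COc1cc(O)c(I)c2oc(=O)c(C)c(C)c12 | intermediate
13 | 7-hydroxy-8-iodo-5-methoxy-3,4-dimethyl-6-(3-methylbut-2-en-1-yl)-2H-chromen-2-one | COc1c(CC=C(C)C)c(O)c(I)c2oc(=O)c(C)c(C)c12 | intermediate
14 | 8-(chloromagnesio)-7-(chloromagnesiooxy)-5-methoxy-3,4-dimethyl-6-(3-methylbut-2-en-1-yl)-2H-chromen-2-one | COc1c(CC=C(C)C)c(O[Mg]Cl)c([Mg]Cl)c2oc(=O)c(C)c(C)c12 | intermediate
15 | 7-hydroxy-8-{hydroxy[(5R,6R)-6-[(1S)-1-hydroxyethyl]-5-methylcyclohex-1-en-1-yl]methyl}-5-methoxy-3,4-dimethyl-6-(3-methylbut-2-en-1-yl)-2H-chromen-2-one, carbinol epimers, present as magnesium alkoxide | COc1c(CC=C(C)C)c(O)c(C(O)C2=CCC[C@@H](C)[C@H]2[C@H](C)O)c2oc(=O)c(C)c(C)c12 | intermediate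
16 | 7-hydroxy-8-{(5R,6R)-6-[(1S)-1-hydroxyethyl]-5-methylcyclohex-1-ene-1-carbonyl}-5-methoxy-3,4-dimethyl-6-(3-methylbut-2-en-1-yl)-2H-chromen-2-one | COc1c(CC=C(C)C)c(O)c(C(=O)C2=CCC[C@@H](C)[C@H]2[C@H](C)O)c2oc(=O)c(C)c(C)c12 | target

**Totals**
Total steps: 9. Longest linear sequence: 6 (steps 1–5, then 9).

**Three steps most likely to fail, with fallbacks**

Step 4. The ester tether prefers the unreactive s‑trans rotamer and the Z‑propenyl dienophile is unactivated, so the cycloaddition may be too slow to outrun diene polymerisation. The fallback sets out from 1 and returns at 7, replacing the intramolecular by an intermolecular Diels–Alder reaction of a Z‑locked chiral butenolide. Carboxylation of the dianion of 1 (n‑BuLi, CO2) gives (4S)-4-hydroxypent-2-ynoic acid F1. Lindlar semihydrogenation with spontaneous lactonisation gives (5S)-5-methylfuran-2(5H)-one F2. Silylation of (E)‑pent‑2‑enal (TBSOTf, Et3N) gives (1E,3E)-1-(tert-butyldimethylsilyloxy)penta-1,3-diene F3. Heating F2 with F3 (PhMe, 150 °C) should add the diene anti to the lactone methyl, endo, with the siloxy carbon bonding to the α‑carbon, giving the 7-silyloxy-3a,4,7,7a-tetrahydro lactone F4. Hydrogenation (H2, Pd/C) gives the 7-silyloxy hexahydro lactone F5. TsOH in warm toluene removes silanol by β‑elimination to give 7. The endo/exo ratio, which sets C5, is the weak point of this fallback.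

Step 9. The exchange next to a magnesium phenoxide may be sluggish, the lactolate may open slowly, and the one‑pot oxidation may be incomplete. The fallback sets out from 13 (with 8) and returns at 16, using a protected, stepwise sequence. MOMCl and i‑Pr2NEt give the 7-(methoxymethoxy) iodide F6. Exchange with i‑PrMgCl·LiCl (−20 °C) and addition to the magnesium lactolate of 8 give, after neutral work‑up, the 7-(methoxymethoxy) diol F7. MnO2 in CH2Cl2 oxidises only the benzylic/allylic alcohol to the 7-(methoxymethoxy) ketone F8. Dilute HCl in MeOH at 40 °C removes the MOM group to give 16.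

Step 8. O‑prenylation can dominate over C‑prenylation at the hindered C6. The fallback sets out from 12 and returns at 13, delivering the prenyl group by a [3,3] shift. O‑Alkylation with 3‑chloro‑3‑methylbut‑1‑yne (K2CO3, KI, CuCl cat., acetone) gives the 7-(2-methylbut-3-yn-2-yloxy) ether F9. Lindlar semihydrogenation gives the 7-(2-methylbut-3-en-2-yloxy) ether F10. Heating in PhNEt2 at 130 °C effects aromatic Claisen rearrangement to C6, the only ortho position that can re‑aromatise, giving 13.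

**Further compounds**
F1 | step 4 | (4S)-4-hydroxypent-2-ynoic acid | C[C@H](O)C#CC(=O)O
F2 | step 4 | (5S)-5-methylfuran-2(5H)-one | C[C@@H]1OC(=O)C=C1
F3 | step 4 | (1E,3E)-1-(tert-butyldimethylsilyloxy)penta-1,3-diene | C/C=C/C=C/O[Si](C)(C)C(C)(C)C
F4 | step 4 | (3S,3aR,4R)-7-(tert-butyldimethylsilyloxy)-3,4-dimethyl-3a,4,7,7a-tetrahydro-2-benzofuran-1(3H)-one | O=C1C2C(O[Si](C)(C)C(C)(C)C)C=C[C@@H](C)[C@H]2[C@H](C)O1
F5 | step 4 | (3S,3aR,4R)-7-(tert-butyldimethylsilyloxy)-3,4-dimethylhexahydro-2-benzofuran-1(3H)-one | O=C1C2C(O[Si](C)(C)C(C)(C)C)CC[C@@H](C)[C@H]2[C@H](C)O1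
F6 | step 9 | 8-iodo-5-methoxy-7-(methoxymethoxy)-3,4-dimethyl-6-(3-methylbut-2-en-1-yl)-2H-chromen-2-one | COc1c(CC=C(C)C)c(OCOC)c(I)c2oc(=O)c(C)c(C)c12
F7 | step 9 | 8-{hydroxy[(5R,6R)-6-[(1S)-1-hydroxyethyl]-5-methylcyclohex-1-en-1-yl]methyl}-5-methoxy-7-(methoxymethoxy)-3,4-dimethyl-6-(3-methylbut-2-en-1-yl)-2H-chromen-2-one | COc1c(CC=C(C)C)c(OCOC)c(C(O)C2=CCC[C@@H](C)[C@H]2[C@H](C)O)c2oc(=O)c(C)c(C)c12
F8 | step 9 | 8-{(5R,6R)-6-[(1S)-1-hydroxyethyl]-5-methylcyclohex-1-ene-1-carbonyl}-5-methoxy-7-(methoxymethoxy)-3,4-dimethyl-6-(3-methylbut-2-en-1-yl)-2H-chromen-2-one | COc1c(CC=C(C)C)c(OCOC)c(C(=O)C2=CCC[C@@H](C)[C@H]2[C@H](C)O)c2oc(=O)c(C)c(C)c12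
F9 | step 8 | 8-iodo-5-methoxy-3,4-dimethyl-7-(2-methylbut-3-yn-2-yloxy)-2H-chromen-2-one | COc1cc(OC(C)(C)C#C)c(I)c2oc(=O)c(C)c(C)c12
F10 | step 8 | 8-iodo-5-methoxy-3,4-dimethyl-7-(2-methylbut-3-en-2-yloxy)-2H-chromen-2-one | COc1cc(OC(C)(C)C=C)c(I)c2oc(=O)c(C)c(C)c12
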